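C1 H2, C2 H (ring fusion), C3 H and C4 Me (epoxide), C5 H2, C6 H (ring fusion), C7 H (isopropyl), C8 H (aroyloxy), C9 H2, C10 (Me, OH). Five-membered ring: C2–C6. Seven-membered ring: C1, C2, C6–C10.
Enabling feature: the arc C8–C9–C10–C1–C2 of the seven-membered ring has oxygen on its end C8 and its centre C10, O-8 and H-2 share a face, and C6 and C7 carry anti hydrogens. Joining O-8 to C2 turns arc plus oxygen into a 4-oxy-3-oxidopyrylium (a kojic-type 4-pyrone) and C6–C7 into an E-alkene tied to C2 by C3–C4–C5.
Target <= debenzylation, C10–OH-directed epoxidation of C3=C4, acylation of C8–OH <= trans-hydroazulene diol 26 <= Li/NH3 reduction, enol triflate and methyl coupling at C4 <= hydroxy enone 20 <= E1cB opening of the C2–O–C8 bridge through a C4 ketone <= bridged alcohol 18.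
18 <= exo methyl addition to C10=O and deletion of C9=O <= adduct 13 <= intramolecular [5+2] cycloaddition of pyrone 11. This makes C2–C6 and C7–C8 and closes the five- and seven-membered rings (and a temporary oxygen bridge) at once; the epoxide ring comes last.
11 <= allomaltol 6 (C1–C3, C8–C10) + (E)-5-methylhex-3-enoic acid 3 (C4–C7, isopropyl) + threo-hydrobenzoin 10 (removable C4 ketal that carries the absolute configuration).

Key step: step 6

Remark on the chemistry: 6, 10 and 27 are taken as commercial (6 is otherwise two steps from kojic acid).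
Faces: β is the face that carries O-8. Seen from the β face, C6→C7→C8→C9→C10→C1→C2 runs clockwise. In the target, O-8, H-2, H-3, H-7, Me-4 and Me-10 are β; H-6, the isopropyl group, HO-10 and the epoxide oxygen are α.

Step 1
Reactants: 1 3-methylbutanal; 2 malonic acid
Product: 3 (E)-5-methylhex-3-enoic acid
Conditions: piperidinium acetate (cat.), DMSO, 100 °C
Reagents that add atoms: none
Why: A Knoevenagel–Doebner condensation under deconjugating conditions should give the 3-alkenoic acid, because the alkylidenemalonic acid isomerises to its β,γ-form before losing CO2, and the isopropyl group strongly favours the E-alkene that later encodes the anti H-6/H-7 pair.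

Step 2
Reactants: 3 (E)-5-methylhex-3-enoic acid
Product: 5 (E)-N-methoxy-N,5-dimethylhex-3-enamide, via acyl imidazolide 4 (not isolated)
Conditions: CDI, CH2Cl2, 0 °C to rt; then MeNH(OMe)·HCl, rt
Reagents that add atoms: N,O-dimethylhydroxylamine hydrochloride, CNOC.Cl; 1,1'-carbonyldiimidazole, O=C(n1ccnc1)n1ccnc1 (atoms kept only in 4)
Why: Weinreb amide formation through the acyl imidazolide is a neutral acyl substitution that should leave the skipped E-alkene in place.

Step 3
Reactants: 6 5-hydroxy-2-methyl-4H-pyran-4-one (allomaltol)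
Product: 7 5-(tert-butyldimethylsilyloxy)-2-methyl-4H-pyran-4-one
Conditions: TBSCl, imidazole, DMF, rt
Reagents that add atoms: tert-butyldimethylsilyl chloride, CC(C)(C)[Si](C)(C)Cl
Why: Standard O-silylation of the acidic enolic hydroxyl protects it against the base of step 4 and installs the group whose migration later unmasks the ylide.

Step 4
Reactants: 7 5-(tert-butyldimethylsilyloxy)-2-methyl-4H-pyran-4-one; 5 (E)-N-methoxy-N,5-dimethylhex-3-enamide
Product: 9 5-(tert-butyldimethylsilyloxy)-2-[(E)-6-methyl-2-oxohept-4-enyl]-4H-pyran-4-one, via lithium dienolate 8 (not isolated)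
Conditions: LiN(SiMe3)2, THF, −78 °C; then 5, −78 to −30 °C; aq NH4Cl
Reagents that add atoms: lithium bis(trimethylsilyl)amide, [Li+].C[Si](C)(C)[N-][Si](C)(C)C (lithium kept only in 8)
Why: Lateral (vinylogous) deprotonation of the 2-methyl group of a 4-pyrone followed by a Weinreb ketone synthesis should form C3–C4, with the chelated tetrahedral adduct masking the acidic product ketone until the quench.

Step 5
Reactants: 9 pyronyl ketone; 10 threo-1,2-diphenylethane-1,2-diol, whichever enantiomer favours the target's series in the cycloaddition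
Product: 11 pyrone ketal (C4 as trans-4,5-diphenyl-1,3-dioxolane)
Conditions: p-TsOH (cat.), benzene, reflux, Dean–Stark
Reagents that add atoms: none
Why: Acid-catalysed ketalisation with water removal protects the doubly activated ketone, the β,γ-unsaturated ketal being the thermodynamic sink so that the alkene stays E and unconjugated, and the C2-symmetric diol creates no new stereocentre at C4.

Step 6
Reactants: 11 pyrone ketal
Product: 13 oxa-bridged [5+2] adduct (C9 ketone; C1=C10 silyl enol ether; C4 ketal), via oxidopyrylium ylide 12 (not isolated)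
Conditions: toluene (0.01 M), BHT (cat.), sealed tube, 170–180 °C; chromatography to remove the diastereomeric adduct
Reagents that add atoms: none
Why: Heat moves the silyl group from O-5 of the pyrone to its carbonyl oxygen (1,4 O-to-O shift) and gives the 4-silyloxy-3-oxidopyrylium 12, whose five-atom four-electron array C8–C9–C10–C1–C2 adds in a concerted, suprafacial way to the C6=C7 alkene; the closest known reaction type is the thermal intramolecular [5+2] cycloaddition of silyloxy-4-pyrones (oxidopyrylium–alkene cycloaddition) over a three-atom tether. The seven-membered ring closes as the cycloaddition ring itself through C2–C6 and C7–C8 with the pyran oxygen left as a C2–O–C8 bridge, and the five-membered ring closes in the same event over C3–C4–C5 in the only mode that so short a tether allows, with C5 exo (syn to the bridge). C2 and C8 are held cis by the bridge, C6 follows from the exo tether (H-6 anti to the bridge), and C7 follows from the E-geometry, which is transferred stereospecifically and puts the isopropyl group endo and H-7 anti to H-6, which is the C6/C7/C8 pattern of the target. The absolute sense rests on the chiral ketal, which makes the two facial modes diastereomeric: it sits on the local twofold axis of the twisted five-membered ring being formed, the favoured helicity (that leading to 13, by choice of the diol enantiomer) keeps its phenyl groups on the side of the small pyran oxygen and of H-6 and not of C1–H and C7, and since these phenyl groups lie far from the reacting carbons and may bias the faces only weakly, the single enantiomer is secured by removing the other adduct here by chromatography or crystallisation. Regiochemistry needs no control beyond the tether, the gem-dialkoxy carbon (Thorpe–Ingold effect) helps the unactivated alkene, and high dilution holds back dimerisation of the ylide. One operation thus turns a flat pyrone with one E-alkene into a tricycle that holds both carbocycles, the configurations at C6, C7 and C8, the C8 oxygen, a masked C10 ketone and, in the C2–O bond β to C4, the handle for its own opening.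

Step 7
Reactants: 13 oxa-bridged [5+2] adduct
Product: 14 C9 tosylhydrazone of 13
Conditions: TsNHNH2, PPTS (cat.), THF, 4 Å MS, 50 °C
Reagents that add atoms: p-toluenesulfonyl hydrazide, Cc1ccc(cc1)S(=O)(=O)NN
Why: Tosylhydrazone condensation can take place only at C9, the single free ketone, since C10 is a silyl enol ether and C4 a ketal.

Step 8
Reactants: 14 C9 tosylhydrazone
Product: 17 oxa-bridged C10 ketone (C1 and C9 as CH2), via allylic diazene 15 (not isolated), via silyl enol ether 16 (not isolated)
Conditions: catecholborane, CHCl3, −10 °C to rt; NaOAc·3H2O, reflux; then Bu4NF, AcOH, THF, 0 °C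
Reagents that add atoms: none
Why: Hydride reduction of the α,β-unsaturated tosylhydrazone and loss of sulfinate give an allylic diazene that expels N2 in a retro-ene reaction (reductive alkene transposition), which deletes the C9 oxygen and shifts the enol ether to C9=C10, so that buffered fluoride then frees the C10 ketone without β-elimination of the bridge.

Step 9
Reactants: 17 oxa-bridged C10 ketone
Product: 18 oxa-bridged tertiary alcohol (10β-Me; 10α-OH)
Conditions: MeMgBr, CeCl3, THF, −78 °C; aq NH4Cl
Reagents that add atoms: methylmagnesium bromide, C[Mg]Br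
Why: The CeCl3-modified Grignard 1,2-addition should come from the exo face syn to the oxygen bridge, because the endo face of the 8-oxabicyclo[3.2.1]octan-3-one is closed by the C6–C7 bridge and its endo isopropyl group, which sets C10 with methyl β and hydroxyl α, while the low basicity avoids β-elimination.

Step 10
Reactants: 18 oxa-bridged tertiary alcohol
Product: 20 hydroxy enone (C4 ketone; C2=C3; 8β-OH; 10α-OH), via bridged C4 ketone 19 (not isolated)
Conditions: 1 M HCl, THF, 40 °C; then DBU, CH2Cl2, 0 °C to rt, short contact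
Reagents that add atoms: water, O
Why: Ketal hydrolysis returns the auxiliary, and the freed C4 ketone opens the bridge by an E1cB elimination (retro-oxa-Michael reaction) in which only C3–H is both acidic and adjacent to a C–O bond standing nearly perpendicular to the cyclopentanone plane, so that C2–O breaks and the oxygen stays on C8 with its configuration.

Step 11
Reactants: 20 hydroxy enone
Product: 22 tris(trimethylsilyl) compound (C3=C4 silyl enol ether; H-2 β), via dilithium enolate alkoxide 21 (not isolated)
Conditions: Li (2.1 equiv), NH3(l)/THF, −78 °C; evaporate NH3; TMSCl (excess), Et3N, DMAP (cat.), THF, −78 °C to rt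
Reagents that add atoms: chlorotrimethylsilane, C[Si](C)(C)Cl; lithium, [Li] (kept only in 21)
Why: Dissolving-metal (Birch-type) reduction of the enone with regiospecific silyl trapping of the enolate should place hydrogen on C2 from the β face, because the C8 hydroxyl that has just left C2 lies over it as internal proton source and the trans-fused enolate is expected to be the more stable one, and it fixes the enolate double bond at C3=C4.

Step 12
Reactants: 22 tris(trimethylsilyl) compound
Product: 24 C4 enol triflate (C3=C4; 8β- and 10α-OTMS), via lithium enolate 23 (not isolated)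
Conditions: MeLi (1.05 equiv), THF, 0 °C; PhNTf2, −78 °C to rt; aq NH4Cl
Reagents that add atoms: N-phenylbis(trifluoromethanesulfonimide), O=S(=O)(N(c1ccccc1)S(=O)(=O)C(F)(F)F)C(F)(F)F; methyllithium, [Li]C (lithium kept only in 23)
Why: Cleavage of the silyl enol ether with MeLi regenerates the C3=C4 lithium enolate without equilibration, and O-sulfonylation with PhNTf2 (enol triflate synthesis) freezes this regiochemistry while the alkyl silyl ethers stay on.

Step 13
Reactants: 24 C4 enol triflate
Product: 26 trans-hydroazulene diol (C3=C4–Me; 8β-OH; 10α-OH), via bis(trimethylsilyl) ether 25 (not isolated)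
Conditions: MeMgBr, Fe(acac)3 (cat.), THF/NMP, −30 to 0 °C; then 1 M HCl, THF, 0 °C
Reagents that add atoms: methylmagnesium bromide, C[Mg]Br
Why: Iron-catalysed Kumada-type cross-coupling of the enol triflate with MeMgBr puts the methyl group on C4 with the double bond held at C3=C4, and dilute acid then removes both trimethylsilyl ethers.

Step 14
Reactants: 26 trans-hydroazulene diol; 27 4-(benzyloxy)benzoyl chloride
Product: 28 C8 4-(benzyloxy)benzoate
Conditions: Et3N, DMAP (cat.), CH2Cl2, rt to 40 °C
Reagents that add atoms: none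
Why: DMAP-catalysed acylation distinguishes the secondary C8–OH from the tertiary C10–OH on steric grounds and proceeds with retention at C8.

Step 15
Reactants: 28 C8 4-(benzyloxy)benzoate
Product: 29 3α,4α-epoxide of 28
Conditions: VO(acac)2 (cat.), t-BuOOH, CH2Cl2, 0 °C to rt
Reagents that add atoms: tert-butyl hydroperoxide, CC(C)(C)OO
Why: Vanadium-catalysed hydroxyl-directed epoxidation should deliver oxygen to the α face of C3=C4, since the only free hydroxyl, the bishomoallylic C10–OH, lies on that face and the β-oriented C8 oxygen is blocked as the ester, which sets C3 and C4.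

Step 16
Reactants: 29 epoxy benzyl ether
Product: 30 target CNP0245441.1
Conditions: H2 (1 atm), Pd/C, EtOAc, rt
Reagents that add atoms: none
Why: Hydrogenolysis of the benzyl aryl ether over Pd/C is neutral and should leave the trialkyl epoxide, the tertiary alcohol and the benzoate untouched, no alkene being left in the molecule.

Compound list
1 | 3-methylbutanal | CC(C)CC=O | starting material
2 | malonic acid | OC(=O)CC(=O)O | starting material
3 | (E)-5-methylhex-3-enoic acid | CC(C)/C=C/CC(=O)O | intermediate
4 | 1-[(E)-5-methylhex-3-enoyl]imidazole | CC(C)/C=C/CC(=O)n1ccnc1 | intermediate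
5 | (E)-N-methoxy-N,5-dimethylhex-3-enamide | CC(C)/C=C/CC(=O)N(C)OC | intermediate
6 | 5-hydroxy-2-methyl-4H-pyran-4-one (allomaltol) | CC1=CC(=O)C(O)=CO1 | starting material
7 | 5-(tert-butyldimethylsilyloxy)-2-methyl-4H-pyran-4-one | CC1=CC(=O)C(O[Si](C)(C)C(C)(C)C)=CO1 | intermediate
8 | lithium 5-(tert-butyldimethylsilyloxy)-2-methylene-2H-pyran-4-olate | [Li+].C=C1C=C([O-])C(O[Si](C)(C)C(C)(C)C)=CO1 | intermediate
9 | 5-(tert-butyldimethylsilyloxy)-2-[(E)-6-methyl-2-oxohept-4-enyl]-4H-pyran-4-one | CC(C)/C=C/CC(=O)CC1=CC(=O)C(O[Si](C)(C)C(C)(C)C)=CO1 | intermediate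
10 | threo-1,2-diphenylethane-1,2-diol (one enantiomer; hand not drawn here or in its ketals) | OC(c1ccccc1)C(O)c1ccccc1 | starting material
11 | 5-(tert-butyldimethylsilyloxy)-2-{[2-[(E)-4-methylpent-2-enyl]-trans-4,5-diphenyl-1,3-dioxolan-2-yl]methyl}-4H-pyran-4-one | CC(C)/C=C/CC1(OC(c2ccccc2)C(c2ccccc2)O1)CC1=CC(=O)C(O[Si](C)(C)C(C)(C)C)=CO1 | intermediate
12 | 4-(tert-butyldimethylsilyloxy)-3-oxidopyrylium ylide with the same ketal side chain at the carbon remote from the oxide | CC(C)/C=C/CC1(OC(c2ccccc2)C(c2ccccc2)O1)Cc1cc(O[Si](C)(C)C(C)(C)C)c([O-])c[o+]1 | intermediate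
13 | [5+2] adduct: C2–O–C8 bridge β, H-6 α, 7-isopropyl α (endo), H-7 β, C9 ketone, C1=C10 TBS enol ether, C4 trans-diphenyldioxolane ketal | CC(C)[C@H]1[C@@H]2CC3(OC(c5ccccc5)C(c5ccccc5)O3)C[C@@]2(O4)C=C(O[Si](C)(C)C(C)(C)C)C(=O)[C@@H]14 | intermediate
14 | C9 tosylhydrazone of 13 | CC(C)[C@H]1[C@@H]2CC3(OC(c5ccccc5)C(c5ccccc5)O3)C[C@@]2(O4)C=C(O[Si](C)(C)C(C)(C)C)C(=NNS(=O)(=O)c5ccc(C)cc5)[C@@H]14 | intermediate
15 | allylic diazene, N=NH on C9 α (endo), C1=C10 TBS enol ether | CC(C)[C@H]1[C@@H]2CC3(OC(c5ccccc5)C(c5ccccc5)O3)C[C@@]2(O4)C=C(O[Si](C)(C)C(C)(C)C)[C@@H](N=N)[C@@H]14 | intermediate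
16 | transposed TBS enol ether, C9=C10, C1 as CH2 | CC(C)[C@H]1[C@@H]2CC3(OC(c5ccccc5)C(c5ccccc5)O3)C[C@@]2(O4)CC(O[Si](C)(C)C(C)(C)C)=C[C@@H]14 | intermediate
17 | oxa-bridged C10 ketone, C4 ketal | CC(C)[C@H]1[C@@H]2CC3(OC(c5ccccc5)C(c5ccccc5)O3)C[C@@]2(O4)CC(=O)C[C@@H]14 | intermediate
18 | oxa-bridged tertiary alcohol, 10β-methyl, 10α-hydroxy, C4 ketal | CC(C)[C@H]1[C@@H]2CC3(OC(c5ccccc5)C(c5ccccc5)O3)C[C@@]2(O4)C[C@@](C)(O)C[C@@H]14 | intermediate
19 | oxa-bridged C4 ketone, 10β-methyl, 10α-hydroxy | CC(C)[C@H]1[C@@H]2CC(=O)C[C@@]2(O4)C[C@@](C)(O)C[C@@H]14 | intermediate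
20 | hydroxy enone: C4 ketone, C2=C3, H-6 α, 7α-isopropyl, 8β-OH, 10β-methyl, 10α-OH | CC(C)[C@H]1[C@@H]2CC(=O)C=C2C[C@@](C)(O)C[C@@H]1O | intermediate
21 | dilithium C3=C4 enolate C8 alkoxide, H-2 β (trans-fused) | [Li+].[Li+].CC(C)[C@H]1[C@@H]2CC([O-])=C[C@H]2C[C@@](C)(O)C[C@@H]1[O-] | intermediate
22 | C3=C4 trimethylsilyl enol ether, 8β- and 10α-OTMS, H-2 β, H-6 α | CC(C)[C@H]1[C@@H]2CC(O[Si](C)(C)C)=C[C@H]2C[C@@](C)(O[Si](C)(C)C)C[C@@H]1O[Si](C)(C)C | intermediate
23 | lithium C3=C4 enolate, 8β- and 10α-OTMS | [Li+].CC(C)[C@H]1[C@@H]2CC([O-])=C[C@H]2C[C@@](C)(O[Si](C)(C)C)C[C@@H]1O[Si](C)(C)C | intermediate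
24 | C4 enol triflate, C3=C4, 8β- and 10α-OTMS | CC(C)[C@H]1[C@@H]2CC(OS(=O)(=O)C(F)(F)F)=C[C@H]2C[C@@](C)(O[Si](C)(C)C)C[C@@H]1O[Si](C)(C)C | intermediate
25 | 4-methyl C3=C4 alkene, 8β- and 10α-OTMS | CC(C)[C@H]1[C@@H]2CC(C)=C[C@H]2C[C@@](C)(O[Si](C)(C)C)C[C@@H]1O[Si](C)(C)C | intermediate
26 | trans-hydroazulene diol: C3=C4–Me, H-2 β, H-6 α, 7α-isopropyl, 8β-OH, 10β-methyl, 10α-OH | CC(C)[C@H]1[C@@H]2CC(C)=C[C@H]2C[C@@](C)(O)C[C@@H]1O | intermediate
27 | 4-(benzyloxy)benzoyl chloride | O=C(Cl)c1ccc(OCc2ccccc2)cc1 | starting material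
28 | C8 4-(benzyloxy)benzoate of 26 | CC(C)[C@H]1[C@@H]2CC(C)=C[C@H]2C[C@@](C)(O)C[C@@H]1OC(=O)c1ccc(OCc2ccccc2)cc1 | intermediate
29 | 3α,4α-epoxide of 28 | CC(C)[C@H]1[C@@H]2C[C@@]3(C)O[C@H]3[C@H]2C[C@@](C)(O)C[C@@H]1OC(=O)c1ccc(OCc2ccccc2)cc1 | intermediate
30 | CNP0245441.1: 3α,4α-epoxy-10α-hydroxy trans-hydroazulene C8β 4-hydroxybenzoate | CC(C)[C@H]1[C@@H]2C[C@@]3(C)O[C@H]3[C@H]2C[C@@](C)(O)C[C@@H]1OC(=O)c1ccc(O)cc1 | target

Total step count: 16. Longest linear sequence: 15 steps (1, 2, 4–16).

Steps most likely to fail

Step 6.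
- What may go wrong: the silyl shift needs a temperature at which the unactivated 1,2-dialkyl alkene, which must bring its isopropyl group under the ylide, may add more slowly than the ylide dimerises or decays. At that temperature the remote ketal may also distinguish the two faces only poorly.
- Fallback: ionic generation of the dipole at room temperature instead of thermal group transfer, from 11 back to 17. MeOTf in CH2Cl2 methylates the pyrone carbonyl to the 4-methoxy-5-silyloxypyrylium triflate F1. CsF removes the silyl group and frees the 4-methoxy-3-oxidopyrylium ylide F2, which should cyclise at room temperature to the methyl enol ether adduct F3, with the diastereomers again separated. TsNHNH2 gives the tosylhydrazone F4, and catecholborane followed by NaOAc·3H2O gives the transposed methyl enol ether F5. Oxalic acid on wet silica gel hydrolyses this to 17 without touching the ketal.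

Step 11.
- What may go wrong: protonation at C2 may take place from the α face (cis-fusion), or proton exchange may scramble the enolate before it is silylated.
- Fallback: catalyst-controlled hydride delivery instead of substrate-controlled protonation, from 20 back to 24. TMSCl and imidazole give the bis(trimethylsilyl) ether of the enone F6. Conjugate reduction with a ligated copper hydride (CuCl, NaOt-Bu, p-tol-BINAP, Ph2SiH2, toluene), using the ligand enantiomer matched to β-face delivery (both are available), gives the diphenylsilyl enol ether F7 regiospecifically. MeLi then frees the enolate 23 and PhNTf2 gives 24.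

Step 8.
- What may go wrong: hydride addition to the hindered hydrazone next to the silyloxy group may be slow or incomplete, or the silyl enol ether may be lost before the diazene has rearranged.
- Fallback: radical deoxygenation instead of the diazene route, from 13 back to 17. Luche reduction (NaBH4, CeCl3·7H2O, MeOH, −78 °C) from the exo face gives the 9α-allylic alcohol F8. PhOC(S)Cl, pyridine and DMAP give the phenyl thionocarbonate F9. A Barton–McCombie reduction (Bu3SnH, AIBN, toluene, 90 °C) passes through a 2-silyloxyallyl radical and gives 16, its C1=C10 isomer F10, or both. Both converge on 17 with Bu4NF/AcOH.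

Further compounds
F1 | step 6 | 4-methoxy-5-(tert-butyldimethylsilyloxy)pyrylium triflate with the ketal side chain | CC(C)/C=C/CC1(OC(c2ccccc2)C(c2ccccc2)O1)Cc1cc(OC)c(O[Si](C)(C)C(C)(C)C)c[o+]1.[O-]S(=O)(=O)C(F)(F)F
F2 | step 6 | 4-methoxy-3-oxidopyrylium ylide with the ketal side chain | CC(C)/C=C/CC1(OC(c2ccccc2)C(c2ccccc2)O1)Cc1cc(OC)c([O-])c[o+]1
F3 | step 6 | [5+2] adduct with C1=C10 methyl enol ether and C9 ketone | CC(C)[C@H]1[C@@H]2CC3(OC(c5ccccc5)C(c5ccccc5)O3)C[C@@]2(O4)C=C(OC)C(=O)[C@@H]14
F4 | step 6 | C9 tosylhydrazone of F3 | CC(C)[C@H]1[C@@H]2CC3(OC(c5ccccc5)C(c5ccccc5)O3)C[C@@]2(O4)C=C(OC)C(=NNS(=O)(=O)c5ccc(C)cc5)[C@@H]14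
F5 | step 6 | transposed methyl enol ether, C9=C10 | CC(C)[C@H]1[C@@H]2CC3(OC(c5ccccc5)C(c5ccccc5)O3)C[C@@]2(O4)CC(OC)=C[C@@H]14
F6 | step 11 | bis(trimethylsilyl) ether of enone 20 | CC(C)[C@H]1[C@@H]2CC(=O)C=C2C[C@@](C)(O[Si](C)(C)C)C[C@@H]1O[Si](C)(C)C
F7 | step 11 | C3=C4 diphenylsilyl enol ether, H-2 β, 8β- and 10α-OTMS | CC(C)[C@H]1[C@@H]2CC(O[SiH](c3ccccc3)c3ccccc3)=C[C@H]2C[C@@](C)(O[Si](C)(C)C)C[C@@H]1O[Si](C)(C)C
F8 | step 8 | 9α-allylic alcohol from 13 | CC(C)[C@H]1[C@@H]2CC3(OC(c5ccccc5)C(c5ccccc5)O3)C[C@@]2(O4)C=C(O[Si](C)(C)C(C)(C)C)[C@@H](O)[C@@H]14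
F9 | step 8 | O-phenyl thionocarbonate of F8 | CC(C)[C@H]1[C@@H]2CC3(OC(c5ccccc5)C(c5ccccc5)O3)C[C@@]2(O4)C=C(O[Si](C)(C)C(C)(C)C)[C@@H](OC(=S)Oc5ccccc5)[C@@H]14
F10 | step 8 | C1=C10 TBS enol ether with C9 as CH2 | CC(C)[C@H]1[C@@H]2CC3(OC(c5ccccc5)C(c5ccccc5)O3)C[C@@]2(O4)C=C(O[Si](C)(C)C(C)(C)C)C[C@@H]14
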